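**Retrosynthetic overview** (ring A = methyl ester ring, ring B = middle ring, ring C = terminal dihydroxy ring)
- The strategy rests on the depside carbonyls. Each is a single carbon held between an aryl carbon and a phenol oxygen: C1(ring B)–C(=O)–O4(ring A) and C1(ring C)–C(=O)–O4(ring B). That carbon is supplied as carbon monoxide.
- The link made last, C1(C)–CO and CO–O4(B), leads back to methyl lecanorate, CO and a dibenzylated orcinol iodide. The link made first, C1(B)–CO and CO–O4(A), leads back to methyl orsellinate, CO and the same iodide.
- The iodide comes from orcinol by double O-benzylation and iodination at the carbon between CH3 and OBn. Hydrogenolysis after each coupling frees the next acceptor hydroxyl.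
- No ring is formed. All three benzene rings are bought (two as orcinol, one as methyl orsellinate) and are joined in the order A+B, then C.

Key step: step 3

Remark: the target has no stereocentre and no configurationally stable axis. It is achiral, so no step needs stereocontrol.

**Step 1**
Reactants: 1 orcinol
Product: 2 1,3-bis(benzyloxy)-5-methylbenzene
Conditions: BnBr (2.3 equiv), K2CO3 (3 equiv), DMF, 60 °C
Reagents that add atoms: benzyl bromide, BrCc1ccccc1
Why: Williamson ether synthesis on both phenoxides, for which carbonate in a polar aprotic solvent favours O- over C-alkylation of the resorcinol.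

**Step 2**
Reactants: 2 1,3-bis(benzyloxy)-5-methylbenzene
Product: 3 1,5-bis(benzyloxy)-2-iodo-3-methylbenzene
Conditions: NIS (1.0 equiv), TFA (10 mol %), MeCN, 0 °C → rt, dark
Reagents that add atoms: N-iodosuccinimide, O=C1CCC(=O)N1I
Why: Electrophilic aromatic iodination should go to the carbon para to one benzyloxy group and ortho to the other, which is less crowded than the carbon between the two benzyloxy groups, as is usual for halogenation of 3,5-dialkoxytoluenes, and one equivalent of NIS limits a second iodination.

**Step 3**
Reactants: 3 1,5-bis(benzyloxy)-2-iodo-3-methylbenzene; 4 methyl orsellinate (1.3 equiv); 5 carbon monoxide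
Product: 6 methyl 4-{[2,4-bis(benzyloxy)-6-methylbenzoyl]oxy}-2-hydroxy-6-methylbenzoate
Conditions: Pd(OAc)2 (5 mol %), Xantphos (7.5 mol %), Et3N (2.5 equiv), CO (5 bar), 4 Å MS, 1,4-dioxane, 90 °C
Reagents that add atoms: carbon monoxide (5), [C-]#[O+]
Why: Pd(0) adds oxidatively into the C–I bond of 3, CO inserts into the aryl–Pd bond (a migration that the two ortho substituents favour by relief of strain), and the phenoxide of 4 replaces iodide on the aroylpalladium(II) and leaves with the aroyl group by reductive elimination, so that C1(ring B)–C(=O) and C(=O)–O4(ring A) are made in one operation. The closest known reaction type is the palladium-catalysed aryloxycarbonylation of aryl iodides with phenols, and alkoxycarbonylation of di-ortho-substituted resorcinol-type iodides is also known, so this is a demanding case of a known reaction. No ring is closed and no stereocentre is made. The step needs site selectivity between the two hydroxyls of 4: O2–H is hydrogen-bonded to the ester carbonyl and shielded by the ester, whereas O4–H is more acidic and unhindered, so only O4 should be acylated. Preference for the ester over the diaryl ether, the deiodinated arene and the carboxylic acid rests on a moderate CO pressure, on the wide-bite-angle ligand, which speeds acyl–oxygen reductive elimination, and on dry conditions. The hindered, electron-rich carbonyl of 6 should resist attack by further phenoxide under an amine base.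

**Step 4**
Reactants: 6 methyl 4-{[2,4-bis(benzyloxy)-6-methylbenzoyl]oxy}-2-hydroxy-6-methylbenzoate
Product: 7 methyl 4-[(2,4-dihydroxy-6-methylbenzoyl)oxy]-2-hydroxy-6-methylbenzoate (methyl lecanorate)
Conditions: H2 (1 atm), 10 % Pd/C, EtOAc–THF, rt
Reagents that add atoms: none
Why: Catalytic hydrogenolysis cleaves both benzyl aryl ethers under neutral conditions in a non-nucleophilic solvent, which leaves the aryl ester and the methyl ester untouched.

**Step 5**
Reactants: 7 methyl lecanorate; 3 1,5-bis(benzyloxy)-2-iodo-3-methylbenzene (1.2 equiv); 5 carbon monoxide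
Product: 8 methyl 4-{[4-{[2,4-bis(benzyloxy)-6-methylbenzoyl]oxy}-2-hydroxy-6-methylbenzoyl]oxy}-2-hydroxy-6-methylbenzoate
Conditions: Pd(OAc)2 (5 mol %), Xantphos (7.5 mol %), Et3N (2.5 equiv), CO (5 bar), 4 Å MS, 1,4-dioxane, 80 °C
Reagents that add atoms: carbon monoxide (5), [C-]#[O+]
Why: This is the same palladium-catalysed aryloxycarbonylation, in which only O4–H of ring B among the three hydroxyls of 7 lacks a hydrogen bond to an ortho ester carbonyl and should therefore capture the aroylpalladium, while the amine base and the lower temperature should spare the hindered depside link already present.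

**Step 6**
Reactants: 8 methyl 4-{[4-{[2,4-bis(benzyloxy)-6-methylbenzoyl]oxy}-2-hydroxy-6-methylbenzoyl]oxy}-2-hydroxy-6-methylbenzoate
Product: 9 methyl 4-{[4-{[2,4-dihydroxy-6-methylbenzoyl]oxy}-2-hydroxy-6-methylbenzoyl]oxy}-2-hydroxy-6-methylbenzoate (methyl gyrophorate, target)
Conditions: H2 (1 atm), 10 % Pd/C, THF–EtOAc, rt
Reagents that add atoms: none
Why: Catalytic hydrogenolysis of the two remaining benzyl ethers is neutral and should leave both depside esters and the methyl ester intact, and THF keeps the tridepside in solution.

**Compound list**
1 | orcinol (5-methylbenzene-1,3-diol) | Cc1cc(O)cc(O)c1 | starting material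
2 | 1,3-bis(benzyloxy)-5-methylbenzene | Cc1cc(OCc2ccccc2)cc(OCc2ccccc2)c1 | intermediate
3 | 1,5-bis(benzyloxy)-2-iodo-3-methylbenzene | Cc1cc(OCc2ccccc2)cc(OCc2ccccc2)c1I | intermediate
4 | methyl orsellinate (methyl 2,4-dihydroxy-6-methylbenzoate) | COC(=O)c1c(C)cc(O)cc1O | starting material
5 | carbon monoxide | [C-]#[O+] | starting material
6 | methyl 4-{[2,4-bis(benzyloxy)-6-methylbenzoyl]oxy}-2-hydroxy-6-methylbenzoate | COC(=O)c1c(C)cc(OC(=O)c2c(C)cc(OCc3ccccc3)cc2OCc2ccccc2)cc1O | intermediate
7 | methyl 4-[(2,4-dihydroxy-6-methylbenzoyl)oxy]-2-hydroxy-6-methylbenzoate (methyl lecanorate) | COC(=O)c1c(C)cc(OC(=O)c2c(C)cc(O)cc2O)cc1O | intermediate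
8 | methyl 4-{[4-{[2,4-bis(benzyloxy)-6-methylbenzoyl]oxy}-2-hydroxy-6-methylbenzoyl]oxy}-2-hydroxy-6-methylbenzoate | COC(=O)c1c(C)cc(OC(=O)c2c(C)cc(OC(=O)c3c(C)cc(OCc4ccccc4)cc3OCc3ccccc3)cc2O)cc1O | intermediate
9 | methyl gyrophorate (achiral) | COC(=O)c1c(C)cc(OC(=O)c2c(C)cc(OC(=O)c3c(C)cc(O)cc3O)cc2O)cc1O | target

**Total step count:** 6
**Longest linear sequence:** 6 (1 → 2 → 3 → 6 → 7 → 8 → 9)

**Steps most likely to fail**

1. **Step 3.** Oxidative addition and acyl transfer at the di-ortho-substituted, electron-rich iodide may be slow. Hydrodeiodination, or capture of the aroylpalladium by traces of water, could then outrun capture by the phenol.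
 - The fallback sets out from 3 and leaves palladium and CO aside.
 - Iodine–magnesium exchange with iPrMgCl·LiCl (THF, 0 °C → rt) should give [2,4-bis(benzyloxy)-6-methylphenyl]magnesium chloride F1.
 - Carboxylation with dry CO2 and work-up with dilute HCl should give 2,4-bis(benzyloxy)-6-methylbenzoic acid F2.
 - Steglich esterification of F2 with 4 (DCC, catalytic DMAP, toluene, rt), the classical depside coupling, acylates only the unchelated 4-hydroxyl and comes back to the route at 6.

2. **Step 5.** Warm amine base may cause acyl migration of the existing depside link through the free phenoxide of 7, or acylation at more than one hydroxyl. The salicylate-type sites of 7 may also bind and slow the catalyst.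
 - The fallback sets out from 7 and from acid F2, which is made from 3 as described under step 3.
 - Trifluoroacetic anhydride in toluene at rt, without any base, should convert the acid into 2,4-bis(benzyloxy)-6-methylbenzoic trifluoroacetic anhydride F3.
 - This electron-rich mixed anhydride transfers its aroyl group to the free 4-hydroxyl of ring B.
 - Any phenol trifluoroacetate formed in passing is lost on bicarbonate work-up, and the sequence comes back to the route at 8.

3. **Step 2.** Iodination may also occur at the carbon between the two benzyloxy groups, or a second iodination may occur, leaving mixtures that are hard to separate.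
 - The fallback sets out from 2.
 - Bromination with NBS (1.0 equiv, CH2Cl2, −20 °C), which is smaller and more para-selective at low temperature, should give 1,5-bis(benzyloxy)-2-bromo-3-methylbenzene F4, a compound that can be purified by crystallisation.
 - Bromine–lithium exchange with n-BuLi (THF, −78 °C) should give [2,4-bis(benzyloxy)-6-methylphenyl]lithium F5.
 - Quenching with I2 at −78 °C places iodine at the carbon that bore bromine and comes back to the route at 3.

**Further compounds**
F1 | step 3 | [2,4-bis(benzyloxy)-6-methylphenyl]magnesium chloride | Cc1cc(OCc2ccccc2)cc(OCc2ccccc2)c1[Mg]Cl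
F2 | step 3 | 2,4-bis(benzyloxy)-6-methylbenzoic acid | Cc1cc(OCc2ccccc2)cc(OCc2ccccc2)c1C(=O)O
F3 | step 5 | 2,4-bis(benzyloxy)-6-methylbenzoic trifluoroacetic anhydride | Cc1cc(OCc2ccccc2)cc(OCc2ccccc2)c1C(=O)OC(=O)C(F)(F)F
F4 | step 2 | 1,5-bis(benzyloxy)-2-bromo-3-methylbenzene | Cc1cc(OCc2ccccc2)cc(OCc2ccccc2)c1Br
F5 | step 2 | [2,4-bis(benzyloxy)-6-methylphenyl]lithium | Cc1cc(OCc2ccccc2)cc(OCc2ccccc2)c1[Li]
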